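**Retrosynthetic overview**
1. 23 ⇒ aldehyde acid 21: both exo-methylenes (C3 and C13) are made last, in one double Mannich methylenation; 21 ⇒ 19 by acidolysis and oxidation.
2. Key step, used instead of the usual aldehyde + bromomethylacrylate allylation/lactonisation on a carvone-type ring: C8-tethered diazomalonate 17 ⇒ cyclopropane-fused lactone 18 (intramolecular carbene cyclopropanation) ⇒ SN2 homoconjugate acetolysis at C6 ⇒ 19. These two steps give the lactone C–C bond, C7, C6 and the 6-acetate.
3. 17 ⇒ cis-8,9-diol 11 ⇒ allylic alcohol 7 (hydroxyl-directed epoxidation, then selenoxide transposition).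
4. 7 ⇒ enal 3 + 1-acetoxybutadiene 4: a catalytic asymmetric Diels–Alder reaction sets C5, C9 and the quaternary C10 at once.
5. Ring order: cyclohexene (step 2) → cyclopropane and γ-lactone together (step 10) → cyclopropane opened (step 11).

Conventions and assumption: ring carbons keep the elemanolide numbers of the target throughout (C5–C10 ring, C7/C8 lactone fusion, C11–C13 lactone, C14 methyl, C1/C2 vinyl, C3/C4/C15 acrolein unit); β = ring face of the C10 methyl, α = face of the C10 vinyl; the target is 5R,6S,7R,8R,9S,10S; silyloxy aldehyde 1 (CAS 89922-82-7) is taken as purchasable.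

**Step 1**
Reactants: 1 3-[(tert-butyldimethylsilyl)oxy]propanal; 2 2-(triphenyl-λ5-phosphanylidene)propanal
Product: 3 (E)-5-[(tert-butyldimethylsilyl)oxy]-2-methylpent-2-enal
Conditions: toluene, 80 °C
Reagents that add atoms: none
Why: Wittig olefination with a stabilised α-branched ylide gives the (E)-trisubstituted enal selectively.

**Step 2**
Reactants: 3 (E)-5-[(tert-butyldimethylsilyl)oxy]-2-methylpent-2-enal; 4 (E)-buta-1,3-dien-1-yl acetate
Product: 5 (1R,5S,6S)-5-{2-[(tert-butyldimethylsilyl)oxy]ethyl}-6-formyl-6-methylcyclohex-2-en-1-yl acetate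
Conditions: (S)-3,3-diphenyl-1-(o-tolyl)tetrahydro-1H,3H-pyrrolo[1,2-c][1,3,2]oxazaborole·HNTf2 (20 mol %), 4 (3 equiv of the commercial E/Z mixture, only E reacts), CH2Cl2, −78 → −40 °C
Reagents that add atoms: none
Why: Catalytic asymmetric Diels–Alder reaction: the 1-acetoxy donor gives the "ortho" regiochemistry, the endo-CHO transition state puts 9-OAc cis to CHO (both α), suprafacial addition to the E-enal puts the C5 chain trans to CHO (β, cis to the methyl), and the protonated oxazaborolidine (antipode set in a test run so that the diene adds to the Cα-Re face of 3) fixes the absolute configuration of C5, C9 and C10.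

**Step 3**
Reactants: 5 (1R,5S,6S)-5-{2-[(tert-butyldimethylsilyl)oxy]ethyl}-6-formyl-6-methylcyclohex-2-en-1-yl acetate
Product: 6 (1R,5S,6S)-5-{2-[(tert-butyldimethylsilyl)oxy]ethyl}-6-ethenyl-6-methylcyclohex-2-en-1-yl acetate
Conditions: Ph3PCH3Br, KN(SiMe3)2, THF, −78 → 0 °C
Reagents that add atoms: methyltriphenylphosphonium bromide (used as its ylide), C[P+](c1ccccc1)(c1ccccc1)c1ccccc1.[Br-]
Why: Wittig methylenation of the neopentyl aldehyde (no α-hydrogen, so no epimerisation or elimination) makes the angular vinyl group, the aldehyde reacting faster than the acetate.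

**Step 4**
Reactants: 6 (1R,5S,6S)-5-{2-[(tert-butyldimethylsilyl)oxy]ethyl}-6-ethenyl-6-methylcyclohex-2-en-1-yl acetate
Product: 7 (1R,5S,6S)-5-{2-[(tert-butyldimethylsilyl)oxy]ethyl}-6-ethenyl-6-methylcyclohex-2-en-1-ol
Conditions: K2CO3 (cat.), MeOH, rt
Reagents that add atoms: none
Why: Base-catalysed transesterification (methanolysis) frees the 9α allylic alcohol and leaves the silyl ether alone.

**Step 5**
Reactants: 7 (1R,5S,6S)-5-{2-[(tert-butyldimethylsilyl)oxy]ethyl}-6-ethenyl-6-methylcyclohex-2-en-1-ol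
Product: 8 7α,8α-epoxy-9α-ol (epoxide cis to the hydroxyl)
Conditions: VO(acac)2 (5 mol %), t-BuOOH, CH2Cl2, 0 °C → rt
Reagents that add atoms: tert-butyl hydroperoxide, CC(C)(C)OO
Why: Hydroxyl-directed vanadium-catalysed epoxidation delivers oxygen to the ring alkene on the face of the 9α-OH (cis epoxy alcohol), and the only homoallylic vinyl group reacts far more slowly.

**Step 6**
Reactants: 8 7α,8α-epoxy-9α-ol
Product: 11 Δ6-ene-8α,9α-diol, via hydroxy selenide 9 (not isolated), via selenoxide 10 (not isolated)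
Conditions: (PhSe)2, NaBH4, EtOH, 60 °C; then THF, 30% H2O2, pyridine, 0 °C → rt
Reagents that add atoms: none
Why: Sharpless–Lauer epoxide-to-allylic-alcohol transposition: benzeneselenolate opens the epoxide trans-diaxially at C7 (the carbon remote from the carbinol, C8 being inductively deactivated), and the selenoxide then undergoes syn-elimination away from the hydroxyl-bearing carbon, so the alkene moves to C6=C7 and C8 keeps its α-oxygen cis to the 9α-OH.

**Step 7**
Reactants: 11 Δ6-ene-8α,9α-diol; 12 3-(tert-butoxy)-3-oxopropanoic acid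
Product: 13 8-O-(tert-butyl malonyl) ester of 11 (9α-OH free)
Conditions: DCC, DMAP (cat.), CH2Cl2, −20 → 0 °C
Reagents that add atoms: none
Why: Steglich esterification is selective for the unhindered allylic 8α-OH, because the 9α-OH is neopentyl (next to the quaternary C10).

**Step 8**
Reactants: 13 8-O-(tert-butyl malonyl) ester; 14 angelic acid [(Z)-2-methylbut-2-enoic acid]
Product: 16 9-O-angeloyl-8-O-(tert-butyl malonyl) diester, via mixed anhydride 15 (not isolated)
Conditions: 14, 2,4,6-Cl3C6H2COCl, Et3N, toluene, rt; then 13, 80 °C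
Reagents that add atoms: none
Why: Yamaguchi esterification run without DMAP acylates the hindered 9α-OH through the mixed anhydride while avoiding nucleophile-induced Z → E isomerisation of the angelate.

**Step 9**
Reactants: 16 9-O-angeloyl-8-O-(tert-butyl malonyl) diester
Product: 17 8-O-(tert-butyl diazomalonyl) 9-O-angelate
Conditions: 4-AcNHC6H4SO2N3, Et3N, MeCN, 0 °C → rt
Reagents that add atoms: 4-acetamidobenzenesulfonyl azide, CC(=O)Nc1ccc(cc1)S(=O)(=O)N=[N+]=[N-]
Why: Regitz diazo transfer to the acidic malonate methylene under conditions that leave the esters untouched.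

**Step 10**
Reactants: 17 8-O-(tert-butyl diazomalonyl) 9-O-angelate
Product: 18 cyclopropane-fused lactone (C11 bonded to C6 and C7 on the α face, C11 carrying CO2t-Bu)
Conditions: Rh2(OAc)4 (2 mol %), ClCH2CH2Cl, 80 °C, slow addition
Reagents that add atoms: none
Why: Intramolecular cyclopropanation by the rhodium carbene: the three-atom ester tether from the 8α-oxygen can reach only the α face of the adjacent C6=C7 alkene, so the γ-lactone closes cis-fused with C11 α at C7, and five-membered closure is preferred over attack on the distant vinyl group or insertion into the acyloxy-deactivated C9–H.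

**Step 11**
Reactants: 18 cyclopropane-fused lactone
Product: 19 6β-acetoxy lactone tert-butyl ester (C11 epimers)
Conditions: CsOAc (5 equiv), AcOH (2 equiv), 18-crown-6, DMSO, 80 °C
Reagents that add atoms: cesium acetate, CC(=O)[O-].[Cs+]
Why: Proposed new method: SN2 homoconjugate (homo-Michael) addition of acetate to the cyclopropane doubly activated by the lactone and ester carbonyls, in which the C6–C11 bond (exo to the lactone and aligned with both carbonyl π* orbitals) breaks, backside attack puts the acetate on the β face of C6 trans to C11 with inversion, and AcOH protonates the stabilised enolate so the opening is not reversed; the closest known reactions are ring openings of 1-alkoxycarbonyl-3-oxabicyclo[3.1.0]hexan-2-ones by azide, thiolate, amine or halide nucleophiles.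

**Step 12**
Reactants: 19 6β-acetoxy lactone tert-butyl ester
Product: 20 hydroxy acid (C11–CO2H, C15–OH)
Conditions: CF3CO2H/CH2Cl2/H2O (10:10:1), 0 °C → rt
Reagents that add atoms: none
Why: Acidolysis cleaves the tert-butyl ester (E1 loss of isobutene) and hydrolyses the primary silyl ether in the same pot, while acetate, angelate and lactone survive.

**Step 13**
Reactants: 20 hydroxy acid
Product: 21 aldehyde acid (C15 aldehyde, C11–CO2H)
Conditions: Dess–Martin periodinane, CH2Cl2, 0 °C → rt
Reagents that add atoms: none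
Why: Dess–Martin oxidation converts the primary alcohol to the aldehyde under non-basic conditions that tolerate the free acid and avoid over-oxidation.

**Step 14**
Reactants: 21 aldehyde acid
Product: 23 target CNP0252310.2, via bis-Mannich base 22 (not isolated)
Conditions: CH2=NMe2+ I− (5 equiv), Et3N, CH2Cl2, rt → 40 °C; then SiO2
Reagents that add atoms: N,N-dimethylmethyleneiminium iodide (Eschenmoser's salt), C=[N+](C)C.[I-]
Why: Double Mannich (Eschenmoser) methylenation: the aldehyde α-CH2 gives a β-amino aldehyde that eliminates Me2NH, and the malonic half-acid carbon gives a β-amino acid that loses CO2 and Me2NH, so C3 and C13 are both created without touching a stereocentre.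

**Compound list**
1 | 3-[(tert-butyldimethylsilyl)oxy]propanal | O=CCCO[Si](C)(C)C(C)(C)C | starting material
2 | 2-(triphenyl-λ5-phosphanylidene)propanal | CC(C=O)=P(c1ccccc1)(c1ccccc1)c1ccccc1 | starting material
3 | (E)-5-[(tert-butyldimethylsilyl)oxy]-2-methylpent-2-enal | O=C/C(C)=C/CCO[Si](C)(C)C(C)(C)C | intermediate
4 | (E)-buta-1,3-dien-1-yl acetate | C=C/C=C/OC(C)=O | starting material
5 | (1R,5S,6S)-5-{2-[(tert-butyldimethylsilyl)oxy]ethyl}-6-formyl-6-methylcyclohex-2-en-1-yl acetate (9α-OAc, 10α-CHO, 10β-Me, 5β-chain) | O=C[C@]1(C)[C@H](OC(C)=O)C=CC[C@H]1CCO[Si](C)(C)C(C)(C)C | intermediate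
6 | (1R,5S,6S)-5-{2-[(tert-butyldimethylsilyl)oxy]ethyl}-6-ethenyl-6-methylcyclohex-2-en-1-yl acetate | C=C[C@]1(C)[C@H](OC(C)=O)C=CC[C@H]1CCO[Si](C)(C)C(C)(C)C | intermediate
7 | (1R,5S,6S)-5-{2-[(tert-butyldimethylsilyl)oxy]ethyl}-6-ethenyl-6-methylcyclohex-2-en-1-ol | C=C[C@]1(C)[C@H](O)C=CC[C@H]1CCO[Si](C)(C)C(C)(C)C | intermediate
8 | 7α,8α-epoxide of 7 (epoxide cis to 9α-OH) | C=C[C@]1(C)[C@H](O)[C@@H]2O[C@@H]2C[C@H]1CCO[Si](C)(C)C(C)(C)C | intermediate
9 | hydroxy selenide: 7β-phenylselanyl-8α,9α-diol | C=C[C@]1(C)[C@H](O)[C@H](O)[C@@H]([Se]c2ccccc2)C[C@H]1CCO[Si](C)(C)C(C)(C)C | intermediate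
10 | selenoxide of 9 (configuration at Se not defined) | C=C[C@]1(C)[C@H](O)[C@H](O)[C@@H]([Se](=O)c2ccccc2)C[C@H]1CCO[Si](C)(C)C(C)(C)C | intermediate
11 | Δ6-ene-8α,9α-diol (10β-Me, 10α-vinyl, 5β-chain) | C=C[C@]1(C)[C@H](O)[C@H](O)C=C[C@H]1CCO[Si](C)(C)C(C)(C)C | intermediate
12 | 3-(tert-butoxy)-3-oxopropanoic acid (mono-tert-butyl malonate) | CC(C)(C)OC(=O)CC(=O)O | starting material
13 | 8-O-(tert-butyl malonyl) ester of 11 | C=C[C@]1(C)[C@H](O)[C@H](OC(=O)CC(=O)OC(C)(C)C)C=C[C@H]1CCO[Si](C)(C)C(C)(C)C | intermediate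
14 | angelic acid, (Z)-2-methylbut-2-enoic acid | C/C=C(/C)C(=O)O | starting material
15 | angelic 2,4,6-trichlorobenzoic anhydride | C/C=C(/C)C(=O)OC(=O)c1c(Cl)cc(Cl)cc1Cl | intermediate
16 | 9-O-angeloyl-8-O-(tert-butyl malonyl) diester | C=C[C@]1(C)[C@H](OC(=O)/C(C)=C\C)[C@H](OC(=O)CC(=O)OC(C)(C)C)C=C[C@H]1CCO[Si](C)(C)C(C)(C)C | intermediate
17 | 8-O-(tert-butyl diazomalonyl) 9-O-angelate | C=C[C@]1(C)[C@H](OC(=O)/C(C)=C\C)[C@H](OC(=O)C(=[N+]=[N-])C(=O)OC(C)(C)C)C=C[C@H]1CCO[Si](C)(C)C(C)(C)C | intermediate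
18 | cyclopropane-fused lactone (α-face cyclopropane C6–C7–C11; C11 bears CO2t-Bu and the lactone carbonyl) | C=C[C@]1(C)[C@H](OC(=O)/C(C)=C\C)[C@@H]2OC(=O)[C@@]3(C(=O)OC(C)(C)C)[C@@H]2[C@H]3[C@H]1CCO[Si](C)(C)C(C)(C)C | intermediate
19 | 6β-acetoxy-9α-angeloyloxy 12,8α-lactone with C11–CO2t-Bu and C15–OTBS (C11 epimers, centre removed in step 14) | C=C[C@]1(C)[C@H](OC(=O)/C(C)=C\C)[C@@H]2OC(=O)C(C(=O)OC(C)(C)C)[C@@H]2[C@@H](OC(C)=O)[C@H]1CCO[Si](C)(C)C(C)(C)C | intermediate
20 | hydroxy acid (C11–CO2H, C15–OH; C11 epimers) | C=C[C@]1(C)[C@H](OC(=O)/C(C)=C\C)[C@@H]2OC(=O)C(C(=O)O)[C@@H]2[C@@H](OC(C)=O)[C@H]1CCO | intermediate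
21 | aldehyde acid (C15 aldehyde, C11–CO2H; C11 epimers) | C=C[C@]1(C)[C@H](OC(=O)/C(C)=C\C)[C@@H]2OC(=O)C(C(=O)O)[C@@H]2[C@@H](OC(C)=O)[C@H]1CC=O | intermediate
22 | bis-Mannich base (CH2NMe2 on C4 and on C11; C4 and C11 not defined) | C=C[C@]1(C)[C@H](OC(=O)/C(C)=C\C)[C@@H]2OC(=O)C(CN(C)C)(C(=O)O)[C@@H]2[C@@H](OC(C)=O)[C@H]1C(CN(C)C)C=O | intermediate
23 | CNP0252310.2, (5R,6S,7R,8R,9S,10S)-6-acetoxy-9-angeloyloxy-15-oxoelema-1,3,11(13)-trien-12,8-olide | C=C[C@]1(C)[C@H](OC(=O)/C(C)=C\C)[C@@H]2OC(=O)C(=C)[C@@H]2[C@@H](OC(C)=O)[C@H]1C(=C)C=O | target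

**Totals:** 14 steps; longest linear sequence 14 steps (1 → 23); the other building blocks (2, 4, 12, 14) are commercial.

**Steps most likely to fail**

Step 2 (asymmetric Diels–Alder with a trisubstituted enal: rate, endo/exo ratio and enantioselectivity are all at stake). Fallback: control by a chiral dienyl ester instead of a chiral catalyst. It sets out from 3 and comes back to the route at 7. Crotonaldehyde is O-acylated (KOtBu, THF, −78 °C; (S)-2-methoxy-2-phenylacetyl chloride) to (E)-buta-1,3-dien-1-yl (S)-2-methoxy-2-phenylacetate F1. BF3·OEt2 (CH2Cl2, −78 °C) then joins 3 and F1 to the 9α-mandelate cycloadduct F2, the phenyl ring shielding one diene face by π-stacking. Wittig methylenation gives the vinyl mandelate F3, and K2CO3/MeOH removes the auxiliary to give 7. The antipodal auxiliary is used if the first run shows the opposite facial sense.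

Step 11 (new homoconjugate acetolysis at a hindered secondary cyclopropane carbon; acetate may be too weak a nucleophile, or the silyl ether oxygen may compete). Fallback: put the oxygen on first and let the tethered malonate be the nucleophile, with an epoxide in place of the cyclopropane and no carbene. It sets out from 16 and comes back at 19. Dimethyldioxirane (acetone, 0 °C) epoxidises the ring alkene on the β face, anti to the two α-acyloxy groups, to give the 6β,7β-epoxide F4; this facial preference is itself uncertain, and any α-epoxide is removed by chromatography. Cs2CO3 in MeCN generates the malonate anion, which opens the epoxide at C7 from the α face (5-exo, SN2) to give the 6β-hydroxy lactone F5. Ac2O, pyridine and DMAP then give 19.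

Step 14 (two methylenations in one pot on a substrate carrying an enal, an α-methylene lactone and liberated amine). Fallback: do the two methylenations one at a time and by different chemistry. It sets out from 20 and comes back at 23. Paraformaldehyde and Et2NH in dioxane at 70 °C (decarboxylative Mannich reaction of the free malonic half-acid) give the α-methylene lactone alcohol F6. Dess–Martin oxidation gives the α-methylene lactone aldehyde F7. Aqueous CH2O with catalytic pyrrolidine/propionic acid in i-PrOH at 45 °C then methylenates the aldehyde to 23.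

**Further compounds**
F1 | step 2 | (E)-buta-1,3-dien-1-yl (S)-2-methoxy-2-phenylacetate | C=C/C=C/OC(=O)[C@@H](OC)c1ccccc1
F2 | step 2 | 9α-mandelate cycloadduct (analogue of 5 with the (S)-2-methoxy-2-phenylacetate in place of acetate) | O=C[C@]1(C)[C@H](OC(=O)[C@@H](OC)c2ccccc2)C=CC[C@H]1CCO[Si](C)(C)C(C)(C)C
F3 | step 2 | vinyl mandelate (analogue of 6) | C=C[C@]1(C)[C@H](OC(=O)[C@@H](OC)c2ccccc2)C=CC[C@H]1CCO[Si](C)(C)C(C)(C)C
F4 | step 11 | 6β,7β-epoxide of 16 | C=C[C@]1(C)[C@H](OC(=O)/C(C)=C\C)[C@H](OC(=O)CC(=O)OC(C)(C)C)[C@H]2O[C@H]2[C@H]1CCO[Si](C)(C)C(C)(C)C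
F5 | step 11 | 6β-hydroxy lactone (19 with OH in place of OAc; C11 epimers) | C=C[C@]1(C)[C@H](OC(=O)/C(C)=C\C)[C@@H]2OC(=O)C(C(=O)OC(C)(C)C)[C@@H]2[C@@H](O)[C@H]1CCO[Si](C)(C)C(C)(C)C
F6 | step 14 | α-methylene lactone alcohol (C15–OH) | C=C[C@]1(C)[C@H](OC(=O)/C(C)=C\C)[C@@H]2OC(=O)C(=C)[C@@H]2[C@@H](OC(C)=O)[C@H]1CCO
F7 | step 14 | α-methylene lactone aldehyde (C4H2–C15HO) | C=C[C@]1(C)[C@H](OC(=O)/C(C)=C\C)[C@@H]2OC(=O)C(=C)[C@@H]2[C@@H](OC(C)=O)[C@H]1CC=O
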